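**Plan**

- Numbering follows 2,3-dimethylchroman-4-one: ring B = O1, C2, C3, C4, C4a, C8a; ring A = C4a, C5(OH), C6, C7(=O), C8, C8a. The retrosynthesis first rejoins 5-OH and CO2H as an enol δ-lactone, then cuts C8–prenyl (dearomative allylation), then ring B at O1–C2, C3–C4 and C4–C4a (oxa-Michael addition, alkyne hydroacylation, formylation).
- Ring A is then cut at C8–C8a. The arene is an isomer of a 2-pyranone whose lactone carbonyl is C8a, whose ring oxygen is the C7 oxygen and whose 6-CH2 is C8. The last cuts are C6–CH(Pr) (Michael addition) and C8–CH2 of the lavandulyl group (alkylation).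
- The feature that allows this: ring A is a 1,3,5-trioxygenated carbocycle (O on C5, C7, C8a), a folded triketide in which C8 lies between two oxygenated carbons. C8–C8a can therefore be made by C-acylation once a pyranone is unravelled.
- Forward order: linear 3,5-dioxo ester → temporary 2-pyranone ring → enol δ-lactone (O5/C6) → ring A (key step) → ring B → quaternary C8 → lactone opening.
- Stereochemistry: lavandulyl centre from an Evans alkylation; CH(Pr) centre from an NHC-catalysed Michael addition; C2/C3 (cis) from a quinine-catalysed oxa-Michael ring closure; C8 from a Pd/chiral-ligand allylic dearomatisation.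

Key step: step 9

Assumption: each catalyst antipode named is the one expected from the accepted stereochemical model (the mirror-image catalyst is used if the sense proves opposite), and the target is taken as the drawn 5-enol/7-keto tautomer.

**Step 1**
Reactants: 1 (S)-4-benzyl-1,3-oxazolidin-2-one; 2 3-methylbut-2-enoyl chloride
Product: 3 (S)-4-benzyl-3-(3-methylbut-2-enoyl)-1,3-oxazolidin-2-one
Conditions: n-BuLi, THF, −78 °C; then 2, −78 → 0 °C
Reagents that add atoms: none
Why: N-acylation of the lithiated Evans oxazolidinone with an acid chloride is a standard imide formation that installs the auxiliary without forming a stereocentre.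

**Step 2**
Reactants: 3 N-senecioyl imide; 4 prenyl bromide (1-bromo-3-methylbut-2-ene)
Product: 5 (S)-4-benzyl-3-[(2S)-5-methyl-2-(prop-1-en-2-yl)hex-4-enoyl]-1,3-oxazolidin-2-one
Conditions: NaN(SiMe3)2, THF, −78 °C; then 4, −78 → −30 °C
Reagents that add atoms: none
Why: Evans auxiliary alkylation in its deconjugative variant, in which the chelated sodium Z-dienolate is prenylated at the α-carbon on the face away from the benzyl group, should set the lavandulyl stereocentre (2S here, the centre that is R in the target).

**Step 3**
Reactants: 5 alkylated imide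
Product: 6 (S)-lavandulol, (2S)-5-methyl-2-(prop-1-en-2-yl)hex-4-en-1-ol
Conditions: LiBH4, H2O (1 equiv), Et2O, 0 °C
Reagents that add atoms: none
Why: Reductive cleavage of an N-acyl oxazolidinone with LiBH4 should give the primary alcohol without touching the stereocentre or the alkenes.

**Step 4**
Reactants: 6 (S)-lavandulol
Product: 7 (S)-lavandulyl iodide, (2S)-1-iodo-5-methyl-2-(prop-1-en-2-yl)hex-4-ene
Conditions: PPh3, imidazole, I2, CH2Cl2, 0 °C
Reagents that add atoms: iodine, II
Why: Appel-type iodination replaces the primary hydroxyl by SN2 at the CH2 carbon, so the adjacent stereocentre is not involved.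

**Step 5**
Reactants: 8 methyl 3,5-dioxohexanoate; 7 (S)-lavandulyl iodide
Product: 9 methyl (8S)-11-methyl-3,5-dioxo-8-(prop-1-en-2-yl)dodec-10-enoate
Conditions: LiN(i-Pr)2 (3.2 equiv), THF, 0 °C; then 7, DMPU, −78 → 0 °C; then 1 M HCl
Reagents that add atoms: none
Why: Polyanion alkylation of a 3,5-dioxo ester, in which the terminal carbanion (C6) of the trianion is the most basic site and is alkylated selectively by the primary iodide, attaches the lavandulyl unit to the future C8.

**Step 6**
Reactants: 9 lavandulyl diketo ester; 10 (E)-hex-2-enal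
Product: 13 (3R)-3-[(8S)-1-methoxy-11-methyl-1,3,5-trioxo-8-(prop-1-en-2-yl)dodec-10-en-4-yl]hexanoic acid, via enol lactone 11 (not isolated), via enol lactone 12 (not isolated)
Conditions: aminoindanol-derived N-mesityl triazolium chloride (10 mol %, antipode giving R), DBU (20 mol %), 3,3′,5,5′-tetra-tert-butyldiphenoquinone (1.1 equiv), THF, 25 °C; then H2O, DMAP (10 mol %), 40 °C
Reagents that add atoms: water, O
Why: NHC-catalysed oxidative Michael addition–lactonisation, in which the most acidic C–H (C4, between the two ketones) adds to the β-carbon of the hexenoyl azolium on the face left open by the chiral catalyst, should set the propyl-bearing centre as R before both regioisomeric enol lactones are hydrolysed to one acid.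

**Step 7**
Reactants: 13 keto acid
Product: 14 (3R)-3-{4-hydroxy-6-[(3S)-6-methyl-3-(prop-1-en-2-yl)hept-5-en-1-yl]-2-oxo-2H-pyran-5-yl}hexanoic acid
Conditions: DBU (2.2 equiv), toluene, 90 °C; then 1 M HCl
Reagents that add atoms: none
Why: Base-mediated cyclisation of a 3,5-dioxo ester to a 4-hydroxy-2-pyranone (the C5 enol oxygen attacks the ester with loss of methanol) is a standard triketide lactonisation and ties the future C7 oxygen to the future C8a.

**Step 8**
Reactants: 14 pyranone acid
Product: 15 bis-lactone: the 2-pyranone of 14 with its 4-oxygen and C5 bridged by the (R)-CH(Pr)–CH2–C(=O) unit as a six-membered enol lactone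
Conditions: EDC·HCl, CH2Cl2, 0 → 25 °C
Reagents that add atoms: none
Why: Carbodiimide-mediated O-acylation of the only free hydroxyl (the vinylogous-acid 4-OH) by the tethered acid closes the six-membered enol lactone, which fixes the lactone on the future O5 and masks both groups.

**Step 9**
Reactants: 15 bis-lactone
Product: 18 (4R)-5,7-dihydroxy-6-[(2R)-5-methyl-2-(prop-1-en-2-yl)hex-4-en-1-yl]-4-propylchroman-2-one, via ketene enolate 16 (not isolated), via cyclohexadienone enolate 17 (not isolated)
Conditions: KN(SiMe3)2 (1.2 equiv), THF (0.02 M), −78 → 25 °C; then 1 M HCl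
Reagents that add atoms: none
Why: Proposed new method: KN(SiMe3)2 removes a proton from the 6-CH2 group of the 2-pyranone (the future C8), the delocalised anion, which is a vinylogous ester enolate, expels the ring oxygen by E1cB to give dienylketene enolate 16, this closes by 6π-electrocyclisation (in polar terms a 6-exo C-acylation of the enolate carbon by the ketene carbon) to dienone 17, and loss of the C8 proton gives the arene, so that the C8–C8a bond of ring A is made. The closest known reaction types are the base-induced recyclisation of 6-alkyl-2-pyranones to phloroglucinols through ring-opened esters (Claisen mode), ketene formation from aryl ester enolates, and the dienylketene electrocyclisation that ends the Danheiser benzannulation and the Moore cyclisation. Ring A is closed in a six-electron disrotatory mode between the ketene carbon (C8a) and the enolate carbon (C8), and the Z geometry of the central C5=C6 double bond that this needs is inherited from the pyranone ring. No stereocentre is formed (C8 becomes aromatic) and neither existing centre carries an acidifying group, so both should survive. The step needs C- over O-reclosure of 16, deprotonation at the 6-CH2 group over the lactone α-CH2 and survival of the enol lactone: O-reclosure only regenerates the pyranone anion while C-closure is made irreversible by aromatisation, the 6-CH2 protons are vinylogous to the pyranone carbonyl and unhindered, and the base is non-nucleophilic while the lactone carbonyl cannot reach the other ortho oxygen, so the lactone should stay on O5.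

**Step 10**
Reactants: 18 dihydrocoumarin diol
Product: 19 (4R)-5,7-dihydroxy-6-[(2R)-lavandulyl]-2-oxo-4-propylchroman-8-carbaldehyde (chroman-2-one numbering)
Conditions: MgCl2, Et3N, (CH2O)n, 4 Å MS, THF, 65 °C
Reagents that add atoms: paraformaldehyde (as formaldehyde), C=O
Why: Casiraghi–Skattebøl ortho-formylation, in which the magnesium phenoxide directs formaldehyde to the only free ring carbon (C8, ortho to the 7-OH) and a second formaldehyde oxidises the benzylic alkoxide, gives the aldehyde under non-acidic conditions that spare the alkenes.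

**Step 11**
Reactants: 19 salicylaldehyde; 20 2-butyne
Product: 21 (4R)-5,7-dihydroxy-6-[(2R)-lavandulyl]-8-[(2E)-2-methylbut-2-enoyl]-4-propylchroman-2-one
Conditions: [RhCl(cod)]2 (2.5 mol %), Fe(C5H4PPh2)2 (5 mol %), Na2CO3 (5 mol %), toluene, 80 °C, sealed tube
Reagents that add atoms: none
Why: Rhodium-catalysed chelation-assisted alkyne hydroacylation of a salicylaldehyde adds the acyl–H bond syn across 2-butyne and should give the (E)-2-methylbut-2-enoyl (tigloyl) ketone directly.

**Step 12**
Reactants: 21 tigloyl phenol
Product: 22 (2R,3S)-7-hydroxy-2,3-dimethyl-8-[(2R)-lavandulyl]chroman-4-one whose O5 and C6 are bridged by the (R)-CH(Pr)–CH2–C(=O) unit as a six-membered aryl lactone (target numbering)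
Conditions: (−)-quinine (20 mol %), chlorobenzene, 14 °C
Reagents that add atoms: none
Why: Quinine-catalysed asymmetric intramolecular oxa-Michael addition of the only hydroxyl ortho to the tigloyl group, followed by kinetic protonation of the enol, should close ring B as the cis-(2R,3S)-2,3-dimethylchromanone with both centres under catalyst control.

**Step 13**
Reactants: 22 tricyclic phenol; 23 prenyl acetate (3-methylbut-2-en-1-yl acetate)
Product: 24 (2R,3S,8R)-dearomatised enol lactone: the target with its carboxyl group closed onto O5
Conditions: Pd2(dba)3·CHCl3 (2.5 mol %), DACH-phenyl Trost ligand (7.5 mol %, antipode matched to the 8R face), K2CO3 (1.1 equiv), THF, 0 °C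
Reagents that add atoms: none
Why: Tsuji–Trost-type palladium-catalysed asymmetric allylic dearomatisation, in which the 7-phenoxide attacks the π-prenyl palladium complex through its ortho carbon C8 at the unsubstituted allyl terminus, should create the quaternary centre as 8R because the chiral ligand selects the ring face.

**Step 14**
Reactants: 24 dearomatised enol lactone
Product: 25 target, (3R)-3-[(2R,3S,8R)-5-hydroxy-2,3-dimethyl-8-(3-methylbut-2-en-1-yl)-8-[(2R)-5-methyl-2-(prop-1-en-2-yl)hex-4-en-1-yl]-4,7-dioxo-2,3-dihydrochromen-6-yl]hexanoic acid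
Conditions: H2O, imidazole (cat.), THF, 25 °C; then pH 4 buffer
Reagents that add atoms: water, O
Why: The 5-O-acyl group of the dearomatised ring is a vinylogous anhydride, so nucleophile-catalysed hydrolysis under near-neutral conditions should free the chelated 5-OH and the carboxylic acid without epimerising C3.

**Compound list**

1 | (S)-4-benzyl-1,3-oxazolidin-2-one | O=C1N[C@@H](Cc2ccccc2)CO1 | starting material
2 | 3-methylbut-2-enoyl chloride | CC(C)=CC(=O)Cl | starting material
3 | (S)-4-benzyl-3-(3-methylbut-2-enoyl)-1,3-oxazolidin-2-one | CC(C)=CC(=O)N1[C@@H](Cc2ccccc2)COC1=O | intermediate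
4 | prenyl bromide | CC(C)=CCBr | starting material
5 | (S)-4-benzyl-3-[(2S)-5-methyl-2-(prop-1-en-2-yl)hex-4-enoyl]-1,3-oxazolidin-2-one | C=C(C)[C@H](CC=C(C)C)C(=O)N1[C@@H](Cc2ccccc2)COC1=O | intermediate
6 | (S)-lavandulol | C=C(C)[C@H](CC=C(C)C)CO | intermediate
7 | (S)-lavandulyl iodide | C=C(C)[C@H](CC=C(C)C)CI | intermediate
8 | methyl 3,5-dioxohexanoate | COC(=O)CC(=O)CC(C)=O | starting material
9 | methyl (8S)-11-methyl-3,5-dioxo-8-(prop-1-en-2-yl)dodec-10-enoate | C=C(C)[C@H](CC=C(C)C)CCC(=O)CC(=O)CC(=O)OC | intermediate
10 | (E)-hex-2-enal | CCC/C=C/C=O | starting material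
11 | enol δ-lactone closed on the C5 oxygen of 9 (R at CH–Pr) | C=C(C)[C@H](CC=C(C)C)CCC1=C(C(=O)CC(=O)OC)[C@H](CCC)CC(=O)O1 | intermediate
12 | enol δ-lactone closed on the C3 oxygen of 9 (R at CH–Pr) | C=C(C)[C@H](CC=C(C)C)CCC(=O)C1=C(CC(=O)OC)OC(=O)C[C@H]1CCC | intermediate
13 | (3R)-3-[(8S)-1-methoxy-11-methyl-1,3,5-trioxo-8-(prop-1-en-2-yl)dodec-10-en-4-yl]hexanoic acid | C=C(C)[C@H](CC=C(C)C)CCC(=O)C(C(=O)CC(=O)OC)[C@H](CCC)CC(=O)O | intermediate
14 | (3R)-3-{4-hydroxy-6-[(3S)-6-methyl-3-(prop-1-en-2-yl)hept-5-en-1-yl]-2-oxo-2H-pyran-5-yl}hexanoic acid | C=C(C)[C@H](CC=C(C)C)CCC1=C([C@H](CCC)CC(=O)O)C(O)=CC(=O)O1 | intermediate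
15 | bis-lactone (2-pyranone with O4/C5 bridged by the (R)-CH(Pr)CH2C(=O) enol lactone) | C=C(C)[C@H](CC=C(C)C)CCC1=C2[C@H](CCC)CC(=O)OC2=CC(=O)O1 | intermediate
16 | dienylketene enolate (potassium salt) | C=C(C)[C@H](CC=C(C)C)CC=C([O-])C1=C(C=C=O)OC(=O)C[C@H]1CCC.[K+] | intermediate
17 | cyclohexa-2,4-dienone enolate (potassium salt) | C=C(C)[C@H](CC=C(C)C)CC1C(=O)C=C2OC(=O)C[C@@H](CCC)C2=C1[O-].[K+] | intermediate
18 | (4R)-5,7-dihydroxy-6-[(2R)-5-methyl-2-(prop-1-en-2-yl)hex-4-en-1-yl]-4-propylchroman-2-one | C=C(C)[C@H](CC=C(C)C)Cc1c(O)c2[C@H](CCC)CC(=O)Oc2cc1O | intermediate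
19 | 8-carbaldehyde of 18 | C=C(C)[C@H](CC=C(C)C)Cc1c(O)c2[C@H](CCC)CC(=O)Oc2c(C=O)c1O | intermediate
20 | 2-butyne | CC#CC | starting material
21 | 8-[(2E)-2-methylbut-2-enoyl] derivative of 18 | C=C(C)[C@H](CC=C(C)C)Cc1c(O)c2[C@H](CCC)CC(=O)Oc2c(C(=O)/C(C)=C/C)c1O | intermediate
22 | (2R,3S)-7-hydroxy-2,3-dimethyl-8-[(2R)-lavandulyl]chroman-4-one with O5/C6 bridged by the (R)-CH(Pr)CH2C(=O) lactone | C=C(C)[C@H](CC=C(C)C)Cc1c(O)c2[C@H](CCC)CC(=O)Oc2c3c1O[C@H](C)[C@H](C)C3=O | intermediate
23 | prenyl acetate | CC(C)=CCOC(C)=O | starting material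
24 | (2R,3S,8R)-dearomatised enol lactone (target with CO2H closed onto O5) | C=C(C)[C@H](CC=C(C)C)C[C@@]1(CC=C(C)C)C(=O)C2=C(OC(=O)C[C@H]2CCC)C3=C1O[C@H](C)[C@H](C)C3=O | intermediate
25 | target | C=C(C)[C@H](CC=C(C)C)C[C@@]1(CC=C(C)C)C(=O)C([C@H](CCC)CC(=O)O)=C(O)C2=C1O[C@H](C)[C@H](C)C2=O | target

**Step count and risks**

Total steps: 14. Longest linear sequence: 14 (steps 1–4 to iodide 7, then steps 5–14).

Steps most likely to fail:

1. Step 9 (proposed new method). The base may deprotonate the lactone α-carbon instead, which would open the enol lactone through a ketene, or intermolecular acyl transfer may outrun the E1cB ring opening and C–C closure. The fallback uses known chemistry and sets out from 9. Claisen-type cyclisation of the 3,5-dioxo ester (NaOMe, MeOH, reflux) should give 2-[(2R)-lavandulyl]benzene-1,3,5-triol F1. NHC-catalysed oxidative annulation of this arene with 10 (catalyst, base and oxidant of step 6, no hydrolysis) should then form the C–C bond at a free ring carbon and close the lactone on the hydroxyl that is not flanked by the lavandulyl group. It comes back to the route at 18.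

2. Step 13. The facial selectivity may be poor, O-prenylation may compete, or reversible ionisation of the new C–C bond may erode the configuration at C8. The fallback sets out from 22. Its potassium phenoxide is alkylated directly with prenyl bromide 4 in toluene (tight ion pair, C-alkylation as in lupulone-type dearomatisations) without a metal catalyst. This should give 24 together with its 8S epimer F2, which is removed by chromatography. It comes back at 24.

3. Step 11. The carbonate may trigger racemic ring closure of the tigloyl phenol as it forms, or the hindered aldehyde may decarbonylate instead of adding to the alkyne. The fallback sets out from 19. Nozaki–Hiyama–Kishi addition of (E)-2-bromobut-2-ene (CrCl2, NiCl2 cat., DMF) to the aldehyde, which leaves the aryl lactone alone, should give the allylic alcohol F3. Oxidation with MnO2 in CH2Cl2 then gives the enone, and the route is rejoined at 21.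

**Further compounds**

F1 | step 9 | 2-[(2R)-5-methyl-2-(prop-1-en-2-yl)hex-4-en-1-yl]benzene-1,3,5-triol | C=C(C)[C@H](CC=C(C)C)Cc1c(O)cc(O)cc1O
F2 | step 13 | 8S epimer of 24 | C=C(C)[C@H](CC=C(C)C)C[C@]1(CC=C(C)C)C(=O)C2=C(OC(=O)C[C@H]2CCC)C3=C1O[C@H](C)[C@H](C)C3=O
F3 | step 11 | (4R)-5,7-dihydroxy-8-[(2E)-1-hydroxy-2-methylbut-2-en-1-yl]-6-[(2R)-lavandulyl]-4-propylchroman-2-one | C=C(C)[C@H](CC=C(C)C)Cc1c(O)c2[C@H](CCC)CC(=O)Oc2c(C(O)/C(C)=C/C)c1O
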